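**Remark on numbering and assumptions.** Target locants are used for every intermediate: ring C1–C9, where C1 carries the conjugated formyl carbon C10, C2 the saturated formyl carbon C11, C3 the side chain C1′–C8′, C4 the acetate, C6 the methyl C12; the olefins are C6=C7 and C9=C1. Compounds 1, 6 and 7 are taken as purchasable (1 is otherwise one C‑allylation from 2‑methylcyclopentane‑1,3‑dione; 6 is one Pinnick oxidation from (S)‑citronellal). Nothing here has been run; all outcomes are expectations.

## Analysis of the target

The target is a xenicane‑type diterpenoid dialdehyde on one nine‑membered carbocycle (C1–C9). The ring holds a skipped diene around the doubly allylic C8: the trisubstituted C6=C7 olefin is E (trans inside the ring), and the C9=C1 enal is cis inside the ring. C2 (R), C3 (R) and C4 (R) are contiguous and all‑trans (C2‑CHO trans to the C3 chain, C3 chain trans to C4‑OAc); the fourth centre, C1′ (S), is exocyclic and next to C3. The sensitive groups are the 1,4‑dialdehyde, whose C2–H is both α to a formyl group and allylic, so that C2 can epimerise and C9=C1 can slip into C1=C2. A free C4–OH would form a lactol with C11, the acetate is base‑labile, and the side‑chain olefin rules out late ozonolysis or hydrogenation. The synthesis is hard because a nine‑membered ring with a trans olefin resists direct closure, and because stereocentres on a floppy medium ring cannot be set reliably by substrate control. The feature that invites the chosen move is that C1 (a latent ketone) and C6 are joined on one side by C7–C8–C9 and on the other by C2–C5. A transannular C1–C6 bond therefore folds the nine‑membered ring into a hydrindane (five‑membered ring C1/C9/C8/C7/C6, six‑membered ring C1–C6). In that hydrindane C2, C3 and C4 sit all‑equatorial on a chair cyclohexane.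

## Retrosynthetic reasoning

**End game (29 back to 22).** The two formyl groups are brought in separately so that the labile 1,4‑dialdehyde exists only in the last step. C11 is carried as a silyl‑protected CH2OH and oxidised last (28 to 29). C10 comes from carbon monoxide by reductive carbonylation of alkenyl triflate 26, which fixes the C9=C1 position and geometry from the kinetic enolate of ketone 22. The C4 silyl ether is exchanged for the acetate at the triflate stage (24 to 26), after the last strongly basic step and before the enal exists.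

**Key disconnection (22 back to 20): the C1–C6 bond.** Ketone 22 is cut across the ring by a retro‑Grob fragmentation. The C1 carbonyl becomes a tertiary alkoxide, C6=C7 becomes a C6–C1 bond plus a C7 sulfonate. The precursor 20 is a cis‑fused hydrindane. The forward reaction has to make the nine‑membered ring and the E olefin stereospecifically, which requires the C7–OTs bond anti‑periplanar to C1–C6. This cut is preferred to any ring closure because it removes ring strain from the bond‑forming events, and because C2, C3 and C4 can be set on a chair.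

**Six‑membered ring (20 back to 17): the C1–C2 bond.** The tertiary carbinol C1 next to C2–C11 is an aldol retron. Keto aldehyde 17 closes by enamine aldolisation onto the only ketone, which also sets C2 under chair control. The cyclopentanone must already carry the C7 tosylate cis to C12 and the correct C6 configuration, because these two elements decide the olefin geometry.

**Chain (17 back to 9 and 5): the C3–C4 bond.** Aldehyde 17 is the one‑carbon homologue of aldehyde 15, which is an Evans syn‑aldol product (12) of imide 9 and aldehyde 5. The syn relationship of C3 and C4 in the chain equals the trans relationship on the ring. C1′ is bought with (S)‑citronellic acid 6.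

**Cyclopentanone fragment (5 back to 1).** Aldehyde 5 comes from ozonolysis of allyl ketone 3. The C7 tosylate cis to C12 comes from ketol 2 by sulfonylation with inversion, since the enzymatic reduction of dione 1 delivers the hydroxyl cis to the allyl group.

## Alternatives that were turned down

**Alternative 1:** (textbook) Cut C9=C1 and close the nine‑membered ring by ring‑closing metathesis of acyclic triene ester A1, using a ruthenium benzylidene such as (H2IMes)(PCy3)Cl2Ru=CHPh (second‑generation Grubbs catalyst); an intramolecular Nozaki–Hiyama–Kishi or B‑alkyl Suzuki closure belongs to the same family. It was turned down for three reasons. The closure must form a trisubstituted, electron‑poor olefin in a ring that already holds a trans olefin. The skipped diene and the side‑chain olefin offer competing metathesis and isomerisation paths. All four stereocentres, including C2 between two branched carbons, would have to be built on an open chain with no relay.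

**Alternative 2:** Cut C8–C9 by an anionic oxy‑Cope ring expansion of trans‑1,2‑dialkenylcyclopentanol A2. A chair transition state would give the E olefin. It was turned down because the [3,3] shift necessarily places the carbonyl 1,5 to the olefin, at C2 instead of C1. That would demand a one‑carbon homologation at a hindered ring ketone plus separate oxidation at C1. In addition, A2 has five contiguous substituted ring carbons, two of them quaternary.

**Alternative 3:** Cut C8–C9 by a Claisen ring expansion of 2‑methylene‑7‑vinyloxepane A3, made by methylenation of the seven‑membered lactone. The connectivity is right (C1 ketone, C6=C7 olefin). It was turned down because the four‑atom tether C2–C5 can only span the six‑centre transition state in an axial or boat‑like arrangement. That puts C5 cis to C8 and gives the cis‑cyclononene. The lactone also needs a tertiary carbinol at C6.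

Key step: step 13

## Route

**Step 1**
Reactants: 1 2‑allyl‑2‑methylcyclopentane‑1,3‑dione
Product: 2 (2S,3S)‑2‑allyl‑3‑hydroxy‑2‑methylcyclopentan‑1‑one (hydroxyl cis to allyl)
Conditions: baker's yeast (Saccharomyces cerevisiae), sucrose, H2O, 30 °C
Reagents that add atoms: none
Why: Enzymatic desymmetrising reduction of a prochiral 2,2‑disubstituted cyclopentane‑1,3‑dione, a long‑established whole‑cell reduction that gives the (2S,3S) ketol; it sets the quaternary centre C6 and a temporary carbinol at C7.

**Step 2**
Reactants: 2 (2S,3S)‑2‑allyl‑3‑hydroxy‑2‑methylcyclopentan‑1‑one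
Product: 3 (1R,2S)‑2‑allyl‑2‑methyl‑3‑oxocyclopentyl 4‑methylbenzenesulfonate (tosyloxy cis to methyl)
Conditions: Zn(OTs)2, PPh3, DIAD, toluene, 0 °C → rt
Reagents that add atoms: zinc 4‑methylbenzenesulfonate, [Zn+2].[O-]S(=O)(=O)c1ccc(C)cc1.[O-]S(=O)(=O)c1ccc(C)cc1
Why: Mitsunobu reaction with a sulfonate nucleophile: SN2 inversion at C7 moves the oxygen from the allyl face to the methyl face, the relationship the fragmentation needs; C6 has no hydrogen, so no elimination toward the ketone is possible.

**Step 3**
Reactants: 3 (1R,2S)‑2‑allyl‑2‑methyl‑3‑oxocyclopentyl tosylate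
Product: 5 (1R,2S)‑2‑methyl‑3‑oxo‑2‑(2‑oxoethyl)cyclopentyl 4‑methylbenzenesulfonate, via ozonide 4 (not isolated)
Conditions: O3, CH2Cl2, −78 °C; then Me2S, −78 °C → rt
Reagents that add atoms: ozone, [O-][O+]=O
Why: Ozonolysis with reductive work‑up; the allyl group is the only olefin and the sulfonate and ketone are inert.

**Step 4**
Reactants: 6 (S)‑3,7‑dimethyloct‑6‑enoic acid ((S)‑citronellic acid); 7 (S)‑4‑benzyloxazolidin‑2‑one
Product: 9 (S)‑4‑benzyl‑3‑[(S)‑3,7‑dimethyloct‑6‑enoyl]oxazolidin‑2‑one, via mixed pivalic anhydride 8 (not isolated)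
Conditions: t‑BuCOCl, Et3N, THF, −20 °C; then 7, LiCl, −20 °C → rt
Reagents that add atoms: none
Why: N‑Acylation of the oxazolidinone through the mixed anhydride; C1′ is not touched.

**Step 5**
Reactants: 9 acyl oxazolidinone; 5 keto aldehyde tosylate
Product: 12 Evans syn‑aldol adduct, (S)‑4‑benzyl‑3‑[(2S,3R)‑3‑hydroxy‑2‑[(S)‑6‑methylhept‑5‑en‑2‑yl]‑4‑[(1S,2R)‑1‑methyl‑5‑oxo‑2‑(tosyloxy)cyclopentyl]butanoyl]oxazolidin‑2‑one, via Z‑boron enolate 10 (not isolated), via boron aldolate 11 (not isolated)
Conditions: Bu2BOTf, i‑Pr2NEt, CH2Cl2, −78 → 0 °C; 5, −78 → 0 °C; then pH 7 buffer, MeOH, H2O2, 0 °C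
Reagents that add atoms: none
Why: Evans syn‑aldol: the Z‑boron enolate reacts through a closed Zimmerman–Traxler chair on the face away from the benzyl group, setting C3 and C4 (target numbering) as the 2,3‑syn pair under reagent control; the aldehyde reacts much faster than the hindered ketone.

**Step 6**
Reactants: 12 aldol adduct
Product: 13 C4 tert‑butyldimethylsilyl ether of 12
Conditions: TBSOTf, 2,6‑lutidine, CH2Cl2, −78 → 0 °C
Reagents that add atoms: tert‑butyldimethylsilyl triflate, CC(C)(C)[Si](C)(C)OS(=O)(=O)C(F)(F)F
Why: Silylation of the secondary alcohol blocks retro‑aldol and lactol or hemiketal formation in the following steps.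

**Step 7**
Reactants: 13 silyl ether imide
Product: 14 S‑ethyl thioester (C3 S, C4 R as in 12)
Conditions: EtSH, n‑BuLi, THF, 0 °C
Reagents that add atoms: ethanethiol, CCS
Why: Thiolate transacylation removes the auxiliary under weakly basic conditions that do not epimerise C3; the neopentyl‑type secondary tosylate is too hindered for displacement.

**Step 8**
Reactants: 14 thioester
Product: 15 aldehyde, C2 at the aldehyde level (C3 S, C4 R)
Conditions: Et3SiH, Pd/C (10 % palladium on carbon), acetone, rt
Reagents that add atoms: none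
Why: Fukuyama reduction of the thioester to the aldehyde, chemoselective beside the ketone, the tosylate and the trisubstituted olefin.

**Step 9**
Reactants: 15 aldehyde
Product: 16 methyl enol ether (E/Z mixture at C2=C11)
Conditions: MeOCH2PPh3Cl, KN(SiMe3)2, THF, −78 → 0 °C
Reagents that add atoms: (methoxymethyl)triphenylphosphonium chloride, COC[P+](c1ccccc1)(c1ccccc1)c1ccccc1.[Cl-]
Why: Wittig methoxymethylenation adds C11; the aldehyde is attacked faster than the ketone flanked by a quaternary carbon, and low temperature protects the α‑centre C3.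

**Step 10**
Reactants: 16 enol ether
Product: 17 keto aldehyde (C11 aldehyde, C2 methylene)
Conditions: 2 M HCl, THF, 0 °C → rt
Reagents that add atoms: water, O
Why: Acid hydrolysis of the enol ether; the secondary TBS ether and the tosylate survive dilute acid.

**Step 11**
Reactants: 17 keto aldehyde
Product: 19 cis‑fused hydrindane diol (C1‑OH, C12 and C7‑OTs on the same face; C2‑CH2OH, C3 chain and C4‑OTBS equatorial and mutually trans), via ketol aldehyde 18 (not isolated)
Conditions: D‑proline (30 mol %), DMSO, rt; then MeOH, NaBH4, 0 °C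
Reagents that add atoms: none
Why: 6‑Enolexo intramolecular aldol under enamine catalysis (Hajos–Parrish‑type ketol formation): the tether can only reach the face of the C1 carbonyl on which it is attached, so the fusion is cis with C1‑OH cis to C12; in the chair transition state the C3 and C4 substituents are equatorial, which with the fixed C6 configuration puts C7 axial, and C2 bonds with its formyl group equatorial; NaBH4 then reduces only the aldehyde because no ketone is left.

**Step 12**
Reactants: 19 hydrindane diol
Product: 20 C11 tert‑butyldiphenylsilyl ether (tertiary C1‑OH free)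
Conditions: TBDPSCl, imidazole, DMF, 0 °C → rt
Reagents that add atoms: tert‑butyl(chloro)diphenylsilane, CC(C)(C)[Si](Cl)(c1ccccc1)c1ccccc1
Why: Selective silylation of the primary alcohol; the tertiary alcohol does not react.

**Step 13**
Reactants: 20 hydrindane γ‑hydroxy tosylate
Product: 22 (E)‑cyclonon‑4‑enone (C1 ketone, E C6=C7, C2‑CH2OTBDPS, C3 chain, C4‑OTBS), via potassium alkoxide 21 (not isolated)
Conditions: KOtBu (1.2 equiv), THF, 0 °C → rt
Reagents that add atoms: none
Why: Grob fragmentation of a 1,3‑diol monosulfonate: the alkoxide lone pair pushes into the C1–C6 bond while that bond donates into the C7–OTs antibonding orbital, so C1=O, C6=C7 and loss of tosylate form one concerted, stereospecific event. The closest known reaction type is the base‑induced fragmentation of hydrindane‑1,3‑diol monosulfonates to cyclononenones, the classical entry to E‑cyclononenes of the caryophyllene type. No ring is closed; the zero‑atom bridge C1–C6 of the bicyclo[4.3.0]nonane is cut and the five‑ and six‑membered rings merge into the nine‑membered ring. The only new stereo‑element is the olefin geometry: in the chair of 20 that keeps the C2, C3 and C4 substituents equatorial, C7 is axial on the cyclohexane, the tosylate (cis to C12 and to C1–O) is anti‑periplanar to C1–C6, and C5–C6 is anti to C7–C8, which is carried into the olefin as C5 trans to C8, that is E. The centres C1 and C6 existed only to enforce this alignment and are destroyed; C2, C3, C4 and C1′ are not touched. The step needs fragmentation to beat E2 loss of sulfonic acid toward C8: the alkoxide is cis to the leaving group, so displacement is impossible, and the aligned C–C bond is the better anti‑periplanar donor once the alkoxide exists. Only a small excess of base at low temperature is used, to limit enolisation of 22 at C2.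

**Step 14**
Reactants: 22 cyclononenone
Product: 24 alkenyl triflate (C9=C1, cis in the ring), via potassium enolate 23 (not isolated)
Conditions: KN(SiMe3)2, THF, −78 °C; then PhNTf2, −78 → −20 °C
Reagents that add atoms: N‑phenylbis(trifluoromethanesulfonimide), O=S(=O)(N(c1ccccc1)S(=O)(=O)C(F)(F)F)C(F)(F)F
Why: Kinetic deprotonation at the C9 methylene rather than at the hindered tertiary C2; a ring that already holds a trans olefin can only take a cis enolate, which fixes the later enal geometry.

**Step 15**
Reactants: 24 alkenyl triflate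
Product: 25 C4 alcohol (C11‑OTBDPS kept)
Conditions: HF (48 % aq.), MeCN, 0 °C → rt
Reagents that add atoms: none
Why: Acidic desilylation removes the secondary TBS ether much faster than the primary TBDPS ether; the alkenyl triflate is stable to acid.

**Step 16**
Reactants: 25 alcohol
Product: 26 C4 acetate
Conditions: Ac2O, pyridine, DMAP (cat.), CH2Cl2, rt
Reagents that add atoms: acetic anhydride, CC(=O)OC(C)=O
Why: Standard acetylation, placed after the last strongly basic step.

**Step 17**
Reactants: 26 alkenyl triflate acetate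
Product: 27 enal (C10 formyl on C1, C9=C1 cis in the ring)
Conditions: Pd(PPh3)4 (5 mol %), CO (1 atm), Bu3SnH (slow addition), THF, 50 °C
Reagents that add atoms: carbon monoxide, [C-]#[O+]
Why: Palladium‑catalysed reductive carbonylation (formylation) of an alkenyl triflate: oxidative addition to zerovalent palladium, CO insertion, hydride transfer from tin, with retention of olefin geometry.

**Step 18**
Reactants: 27 enal silyl ether
Product: 28 primary alcohol at C11
Conditions: HF·pyridine, pyridine, THF, 0 °C → rt
Reagents that add atoms: none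
Why: Buffered fluoride desilylation; the acetate and the enal tolerate these conditions.

**Step 19**
Reactants: 28 primary alcohol
Product: 29 target dialdehyde
Conditions: Dess–Martin periodinane, pyridine, CH2Cl2, 0 °C → rt
Reagents that add atoms: none
Why: Dess–Martin oxidation under buffered, non‑enolising conditions, so the labile C2 centre and the C9=C1 position are exposed only in the last step.

## Compound list

1 | 2‑allyl‑2‑methylcyclopentane‑1,3‑dione | C=CCC1(C)C(=O)CCC1=O | starting material
2 | (2S,3S)‑2‑allyl‑3‑hydroxy‑2‑methylcyclopentan‑1‑one | C=CC[C@@]1(C)[C@@H](O)CCC1=O | intermediate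
3 | (1R,2S)‑2‑allyl‑2‑methyl‑3‑oxocyclopentyl 4‑methylbenzenesulfonate | C=CC[C@@]1(C)[C@H](OS(=O)(=O)c2ccc(C)cc2)CCC1=O | intermediate
4 | ozonide (1,2,4‑trioxolane) of 3, mixture at the trioxolane carbon | C1(C[C@@]2(C)[C@H](OS(=O)(=O)c3ccc(C)cc3)CCC2=O)OCOO1 | intermediate
5 | (1R,2S)‑2‑methyl‑3‑oxo‑2‑(2‑oxoethyl)cyclopentyl 4‑methylbenzenesulfonate | O=CC[C@@]1(C)[C@H](OS(=O)(=O)c2ccc(C)cc2)CCC1=O | intermediate
6 | (S)‑3,7‑dimethyloct‑6‑enoic acid | OC(=O)C[C@@H](C)CCC=C(C)C | starting material
7 | (S)‑4‑benzyloxazolidin‑2‑one | O=C1N[C@@H](Cc2ccccc2)CO1 | starting material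
8 | mixed pivalic (S)‑citronellic anhydride | CC(C)(C)C(=O)OC(=O)C[C@@H](C)CCC=C(C)C | intermediate
9 | (S)‑4‑benzyl‑3‑[(S)‑3,7‑dimethyloct‑6‑enoyl]oxazolidin‑2‑one | O=C(C[C@@H](C)CCC=C(C)C)N1C(=O)OC[C@@H]1Cc1ccccc1 | intermediate
10 | Z‑dibutylboron enolate of 9 | CCCCB(CCCC)O/C(=C\[C@@H](C)CCC=C(C)C)N1C(=O)OC[C@@H]1Cc1ccccc1 | intermediate
11 | dibutylboron aldolate of 12 | CCCCB(CCCC)O[C@H](C[C@@]1(C)[C@H](OS(=O)(=O)c2ccc(C)cc2)CCC1=O)[C@H]([C@@H](C)CCC=C(C)C)C(=O)N1C(=O)OC[C@@H]1Cc1ccccc1 | intermediate
12 | Evans syn‑aldol adduct (C3 S, C4 R; 2,3‑syn) | O[C@H](C[C@@]1(C)[C@H](OS(=O)(=O)c2ccc(C)cc2)CCC1=O)[C@H]([C@@H](C)CCC=C(C)C)C(=O)N1C(=O)OC[C@@H]1Cc1ccccc1 | intermediate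
13 | C4 TBS ether of 12 | CC(C)(C)[Si](C)(C)O[C@H](C[C@@]1(C)[C@H](OS(=O)(=O)c2ccc(C)cc2)CCC1=O)[C@H]([C@@H](C)CCC=C(C)C)C(=O)N1C(=O)OC[C@@H]1Cc1ccccc1 | intermediate
14 | S‑ethyl thioester | CC(C)(C)[Si](C)(C)O[C@H](C[C@@]1(C)[C@H](OS(=O)(=O)c2ccc(C)cc2)CCC1=O)[C@H]([C@@H](C)CCC=C(C)C)C(=O)SCC | intermediate
15 | aldehyde (C2 formyl) | CC(C)(C)[Si](C)(C)O[C@H](C[C@@]1(C)[C@H](OS(=O)(=O)c2ccc(C)cc2)CCC1=O)[C@H]([C@@H](C)CCC=C(C)C)C=O | intermediate
16 | methyl enol ether, E/Z mixture | CC(C)(C)[Si](C)(C)O[C@H](C[C@@]1(C)[C@H](OS(=O)(=O)c2ccc(C)cc2)CCC1=O)[C@H]([C@@H](C)CCC=C(C)C)C=COC | intermediate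
17 | keto aldehyde (C11 formyl, C2 methylene) | CC(C)(C)[Si](C)(C)O[C@H](C[C@@]1(C)[C@H](OS(=O)(=O)c2ccc(C)cc2)CCC1=O)[C@H]([C@@H](C)CCC=C(C)C)CC=O | intermediate
18 | cis‑fused hydrindane ketol aldehyde (C1‑OH, C12, C7‑OTs on one face; C2‑CHO, C3 chain, C4‑OTBS equatorial) | CC(C)(C)[Si](C)(C)O[C@@H]1C[C@@]2(C)[C@H](OS(=O)(=O)c3ccc(C)cc3)CC[C@@]2(O)[C@H](C=O)[C@H]1[C@@H](C)CCC=C(C)C | intermediate
19 | cis‑fused hydrindane diol (C11 alcohol) | CC(C)(C)[Si](C)(C)O[C@@H]1C[C@@]2(C)[C@H](OS(=O)(=O)c3ccc(C)cc3)CC[C@@]2(O)[C@H](CO)[C@H]1[C@@H](C)CCC=C(C)C | intermediate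
20 | C11 TBDPS ether of 19 (fragmentation substrate) | CC(C)(C)[Si](C)(C)O[C@@H]1C[C@@]2(C)[C@H](OS(=O)(=O)c3ccc(C)cc3)CC[C@@]2(O)[C@H](CO[Si](c4ccccc4)(c5ccccc5)C(C)(C)C)[C@H]1[C@@H](C)CCC=C(C)C | intermediate
21 | potassium alkoxide of 20 | CC(C)(C)[Si](C)(C)O[C@@H]1C[C@@]2(C)[C@H](OS(=O)(=O)c3ccc(C)cc3)CC[C@@]2([O-])[C@H](CO[Si](c4ccccc4)(c5ccccc5)C(C)(C)C)[C@H]1[C@@H](C)CCC=C(C)C.[K+] | intermediate
22 | (E)‑cyclononenone (C1 ketone, E C6=C7, C2‑CH2OTBDPS, C3 chain, C4‑OTBS) | O=C1CC/C=C(C)/C[C@@H](O[Si](C)(C)C(C)(C)C)[C@H]([C@@H](C)CCC=C(C)C)[C@H]1CO[Si](c2ccccc2)(c3ccccc3)C(C)(C)C | intermediate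
23 | potassium enolate of 22 (C9=C1) | [K+].[O-]/C1=C/C/C=C(C)/C[C@@H](O[Si](C)(C)C(C)(C)C)[C@H]([C@@H](C)CCC=C(C)C)[C@H]1CO[Si](c2ccccc2)(c3ccccc3)C(C)(C)C | intermediate
24 | alkenyl triflate (C4‑OTBS) | FC(F)(F)S(=O)(=O)O/C1=C/C/C=C(C)/C[C@@H](O[Si](C)(C)C(C)(C)C)[C@H]([C@@H](C)CCC=C(C)C)[C@H]1CO[Si](c2ccccc2)(c3ccccc3)C(C)(C)C | intermediate
25 | alkenyl triflate, C4 alcohol | FC(F)(F)S(=O)(=O)O/C1=C/C/C=C(C)/C[C@@H](O)[C@H]([C@@H](C)CCC=C(C)C)[C@H]1CO[Si](c2ccccc2)(c3ccccc3)C(C)(C)C | intermediate
26 | alkenyl triflate, C4 acetate | FC(F)(F)S(=O)(=O)O/C1=C/C/C=C(C)/C[C@@H](OC(C)=O)[C@H]([C@@H](C)CCC=C(C)C)[C@H]1CO[Si](c2ccccc2)(c3ccccc3)C(C)(C)C | intermediate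
27 | enal, C4 acetate, C11‑OTBDPS | O=C/C1=C/C/C=C(C)/C[C@@H](OC(C)=O)[C@H]([C@@H](C)CCC=C(C)C)[C@H]1CO[Si](c2ccccc2)(c3ccccc3)C(C)(C)C | intermediate
28 | enal, C4 acetate, C11 alcohol | O=C/C1=C/C/C=C(C)/C[C@@H](OC(C)=O)[C@H]([C@@H](C)CCC=C(C)C)[C@H]1CO | intermediate
29 | target: (2R,3R,4R,1′S)‑4‑acetoxy dialdehyde, E C6=C7, C9=C1 cis in the ring | CC(=O)O[C@@H]1C/C(C)=C/C/C=C(/C=O)[C@H](C=O)[C@H]1[C@@H](C)CCC=C(C)C | target

## Step count and least certain steps

Total step count: 19. Longest linear sequence: 18 (steps 1–3 and 5–19, from 1); step 4 is a one‑step side branch.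

**Step 13 (key step).** The most likely failures are incomplete population of the conformer in which C7–OTs is anti‑periplanar to C1–C6, so that E2 loss of the sulfonate toward C8 competes, and base‑induced epimerisation at C2 of the product ketone. Fallback: set out from 17 and merge cyclisation and ring expansion into one cascade. After enamine aldolisation to 18, KOtBu is added to the crude ketol. The aldolate stereoisomers interconvert by retro‑aldol and aldol, and each one that reaches the aligned geometry fragments irreversibly, giving the nine‑membered 2‑(hydroxymethylene) ketone F1. Chemoselective reduction of its formyl group with NaBH(OAc)3 in AcOH gives the 2‑(hydroxymethyl) ketone F2. Silylation with TBDPSCl and imidazole returns to the route at 22. In this variant C2 is set by protonation rather than by the chair.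

**Step 2.** Displacement at a secondary carbinol next to a quaternary carbon is slow, so elimination toward C8 or incomplete inversion with the weakly nucleophilic sulfonate may take over. Fallback: set out from 2 and separate inversion from activation. Mitsunobu esterification with 4‑nitrobenzoic acid, PPh3 and DIAD gives the inverted (1R,2S)‑2‑allyl‑2‑methyl‑3‑oxocyclopentyl 4‑nitrobenzoate F3. Methanolysis with K2CO3 in MeOH gives (2S,3R)‑2‑allyl‑3‑hydroxy‑2‑methylcyclopentan‑1‑one F4. Tosylation with TsCl, pyridine and DMAP, with retention, returns to the route at 3.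

**Step 11.** Enamine addition to a ketone flanked by a quaternary carbon may be slow, which would leave time for dehydration of the ketol or for intermolecular aldol reactions; the C2 epimer may also form. Fallback: set out from 16 and use the enol ether itself as the nucleophile in a Lewis‑acid‑promoted (TiCl4, CH2Cl2, −78 °C) Mukaiyama‑ or Prins‑type addition to the C1 ketone. Aqueous work‑up gives 18, and NaBH4 reduction returns to the route at 19. No new compound is involved.

**Step 17.** Hydride transfer to the alkenylpalladium species before CO insertion would give simple reduction of the triflate; CO insertion next to the branched C2 may be slow. Fallback: set out from 22 and install C10 by a Shapiro reaction. Condensation with 2,4,6‑triisopropylbenzenesulfonyl hydrazide gives the hydrazone F5. Treatment with n‑BuLi and then DMF gives the C4‑silylated enal F6, the alkenyllithium forming at the less hindered C9 side. Removal of the TBS group with aqueous HF in MeCN gives the C4 hydroxy enal F7. Acetylation with Ac2O and pyridine returns to the route at 27.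

## Further compounds

F1 | step 13 | nine‑membered 2‑(hydroxymethylene) ketone (E C6=C7, C4‑OTBS) | O=C1CC/C=C(C)/C[C@@H](O[Si](C)(C)C(C)(C)C)[C@H]([C@@H](C)CCC=C(C)C)/C1=C/O
F2 | step 13 | nine‑membered 2‑(hydroxymethyl) ketone (E C6=C7, C4‑OTBS) | O=C1CC/C=C(C)/C[C@@H](O[Si](C)(C)C(C)(C)C)[C@H]([C@@H](C)CCC=C(C)C)[C@H]1CO
F3 | step 2 | (1R,2S)‑2‑allyl‑2‑methyl‑3‑oxocyclopentyl 4‑nitrobenzoate | C=CC[C@@]1(C)[C@H](OC(=O)c2ccc(cc2)[N+](=O)[O-])CCC1=O
F4 | step 2 | (2S,3R)‑2‑allyl‑3‑hydroxy‑2‑methylcyclopentan‑1‑one | C=CC[C@@]1(C)[C@H](O)CCC1=O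
F0 | step 11 | none | none
F5 | step 17 | 2,4,6‑triisopropylbenzenesulfonyl hydrazone of 22 | CC(C)c1cc(C(C)C)c(c(c1)C(C)C)S(=O)(=O)NN=C1CC/C=C(C)/C[C@@H](O[Si](C)(C)C(C)(C)C)[C@H]([C@@H](C)CCC=C(C)C)[C@H]1CO[Si](c2ccccc2)(c3ccccc3)C(C)(C)C
F6 | step 17 | enal with C4‑OTBS and C11‑OTBDPS | O=C/C1=C/C/C=C(C)/C[C@@H](O[Si](C)(C)C(C)(C)C)[C@H]([C@@H](C)CCC=C(C)C)[C@H]1CO[Si](c2ccccc2)(c3ccccc3)C(C)(C)C
F7 | step 17 | enal with C4 alcohol and C11‑OTBDPS | O=C/C1=C/C/C=C(C)/C[C@@H](O)[C@H]([C@@H](C)CCC=C(C)C)[C@H]1CO[Si](c2ccccc2)(c3ccccc3)C(C)(C)C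
A1 | alternative 1 | acyclic triene ester for ring‑closing metathesis at C9=C1 | C=CC/C=C(C)/C[C@@H](OC(C)=O)[C@H]([C@@H](C)CCC=C(C)C)[C@@H](CO[Si](C)(C)C(C)(C)C)C(=C)C(=O)OC
A2 | alternative 2 | trans‑1,2‑dialkenylcyclopentanol for anionic oxy‑Cope ring expansion | C=C[C@@]1(C)C[C@@H](O[Si](C)(C)C(C)(C)C)[C@H]([C@@H](C)CCC=C(C)C)[C@]1(O)C(=C)CO[Si](C)(C)C(C)(C)C
A3 | alternative 3 | 2‑methylene‑7‑methyl‑7‑vinyloxepane for Claisen ring expansion | C=C[C@]1(C)C[C@@H](O[Si](C)(C)C(C)(C)C)[C@H]([C@@H](C)CCC=C(C)C)[C@@H](CO[Si](C)(C)C(C)(C)C)C(=C)O1
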